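## Analysis of the target

Compound 19 is a C10 halogenated oxolane. Its ring atoms are numbered O1, C2 (quaternary, with methyl and (E)-2-bromoethenyl), C3 (CHBr), C4 (CH2) and C5 (CH bearing C1', a carbon that carries Br, CH3 and CH2Cl); this atom numbering is used for every intermediate below, whatever locants its systematic name uses. There are four stereocentres, C2 (S), C3 (R), C5 (R) and C1' (R). On the ring the C2 methyl group, the C3 bromine and the C5 side chain share one face (the "lower face"), the bromoalkene sits on the other, and C1' lies outside the ring, so ring bias cannot set it. The sensitive groups are the tertiary bromide with its vicinal primary chloride (elimination, ionisation, halogen shifts), the secondary bromide at C3 (E2 toward C4), the bromoalkene (halogen–metal exchange, reduction) and the tertiary allylic ether at C2 (acid). The difficulty lies in the two fully substituted carbons C2 and C1' that flank the ring: bromine must enter at C3 next to C2 and cis to its methyl group, C3 must be told apart from C4, and C1' needs a tertiary bromide of defined configuration with chlorine, not bromine, on the primary carbon. The feature used is that C2 carries a two-carbon unsaturated arm and is joined through C3–C4 to C5, so a C3=C4 double bond can be made by ring-closing metathesis of an ether whose carbinol carbon bears two identical vinyl groups and whose C5 bears one. The vinyl group that does not react is the precursor of the bromoalkene, the carbinol carbon becomes the stereocentre C2 on ring closure, and the new ring alkene is the entry to the C3 bromide.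

## Retrosynthetic reasoning

**C1'–Br (19 to 17).** The tertiary bromide is the function least likely to survive base, Lewis acids or reducing metals, so it is cut first and made last. The precursor is the tertiary alcohol 17, in which C1' is already a stereocentre. The forward step has to replace OH by Br with retention.

**C1'–CH3 and C1'–CH2Cl (17 to 16 to 15).** C1' needs its own control element. A carbonyl group at C1' next to the ring oxygen allows chelation control, so the methyl group is cut to give chloromethyl ketone 16. This order is chosen over the reverse (a methyl ketone plus a chloromethyl nucleophile) because chelate-controlled methyl addition to 16 gives the R carbinol, which is the one a retentive substitution needs. Ketone 16 is cut at C1'–CH2Cl back to ester 15, so C1' travels through the route as a carboxyl carbon.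

**Bromoalkene (15 to 14 to 12).** The Cα=Cβ bond is cut to aldehyde 14, which has no α-hydrogen and cannot epimerise at C2. Aldehyde 14 comes from the vinyl group of 12 by oxidative cleavage. The E geometry is set in the olefination, and the vinyl group is the spare arm of the key step.

**C3–Br (12 to 10).** The C–Br bond is cut to alcohol 10, which has the opposite configuration at C3, so the forward step is a displacement with inversion. It is placed after the C5 arm has become an ester, so that no free hydroxyl group can attack C3 from the lower face, and before the vinyl group is cleaved.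

**C5 oxidation level and C4–H (10 to 9 to 8 to 6 to 5).** Ester 10 and acid 9 come from the primary alcohol of diol 8. Diol 8 is cut at C4–H back to epoxide 6, whose oxygen sits on the upper face. The CH2O group on the lower face of C5 is the only handle that distinguishes C4 from C3, so the C5 arm stays at the alcohol level until the hydride has been delivered and is oxidised only afterwards. Epoxide 6 comes from ring alkene 5 by attack anti to the C5 arm.

**Key disconnection, C3=C4 (5 to 4).** Cutting the ring alkene gives triene 4. This removes the ring and the stereocentre C2 in one operation, because C2 in 4 carries two identical vinyl groups. The forward reaction must close the five-membered ring, expel the two terminal CH2 groups, and choose the vinyl group that leaves the methyl group cis to the C5 arm. A cut at a ring C–O bond would need C2 or C5 as a preformed electrophile with its stereochemistry; the C3=C4 cut needs only C5.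

**C5–O (4 to 2 and 3) and 2 to 1.** The ether bond between C5 and oxygen is cut to the achiral tertiary alcohol 3 and the symmetrical bis-carbonate 2, made from diol 1. A tertiary alkoxide can be joined to a secondary allylic carbon only through a metal–allyl intermediate, and a branched-selective, ligand-controlled substitution sets C5, the single stereocentre the key step needs. The C5 arm is carried as CH2OCO2Me. An arm with a fully substituted carbon, such as a ketal-masked acetyl group, would make this etherification too congested and would later shield C4 from hydride.

## Alternatives that were turned down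

**Alternative 1:** The cut is at C4–C5 and C2–C3 together. In the forward sense a strong Lewis acid opens a cyclic acetal to an oxocarbenium ion, a vinyl group closes onto it (Prins) to give an oxane cation, and a pinacol-type 1,2-shift contracts this to the 3-acetyl oxolane A1. For it: the ring, two C–C bonds and the relative configuration of C2, C3 and C5 come from one ordered cationic cascade, the alkyne arm needs no oxidative cleavage, and the side chain arrives complete. On ring stereocontrol and convergence it is stronger than the chosen route, which depends on a weak 1,3-bias. Against it: the acetyl group of A1 is cis to the C2 methyl group, on the face the bromine must occupy. Exchanging it for bromine therefore needs epimerisation at C3, Baeyer–Villiger degradation, hydrolysis and then the same rear-side displacement next to C2 that the chosen route needs, four steps for one C–Br bond. The tertiary bromide with its β-chlorine must be built with its configuration into an acyclic component and then survive a Lewis acid that ionises a C–O bond two atoms away. The other component needs an enantiopure fully substituted carbinol. In its place the chosen route introduces all four halogens after the ring exists, the tertiary bromide last, and needs one stereocentre, made by asymmetric catalysis, before the key step.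

**Alternative 2:** The cut is at C4–C5. A dirhodium carbenoid from a terminal diazo ketone inserts into the allylic O–CH2 bond of a methallyl ether and closes the oxolan-3-one A2. For it: C3 is oxygenated by construction, so the C3/C4 question that the chosen route answers with a directed hydride delivery does not arise. On that point and on the number of steps to the ring it is stronger. Against it: C2 must be brought in as an enantiopure tertiary propargylic ether. C5 depends on the diastereoselectivity of the insertion, which competes with cyclopropanation of the methallyl alkene. Hydride should reduce the C3 ketone of A2 from the face of the slim alkyne, which gives the alcohol cis to the methyl group, the wrong epimer for a single inversion to 19. The isopropenyl group gives no handle for C1' and would have to take bromine at the tertiary and chlorine at the primary carbon, against the normal sense of bromine–chlorine addition. In its place the chosen route has a carbonyl group at C1' for chelation control and puts the C3 oxygen on the correct face through epoxide 6.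

**Alternative 3:** The cut is at the ring C–O bond of the quaternary carbon, by oxygen insertion into a cyclobutanone from a ketene cycloaddition. A peracid inserts oxygen next to the more substituted α-carbon with retention and gives the γ-lactone A3. For it: the insertion is regio- and stereospecific. A3 has the C3 oxygen trans to the methyl group, as one inversion to bromide requires, and the C2/C3 relationship is locked in the four-membered ring. On that relationship it is stronger than the chosen route, where it depends on group selection in the metathesis and on the face of epoxidation. Against it: the lactone carbonyl is C5 of 19, so the whole side chain must be added to the lactone and the lactol reduced through an oxocarbenium ion, which sets C5 late with uncertain 2,5-selectivity. The cycloaddition gives racemic material, and the benzyl ether must be removed without hydrogenating the vinyl group. In its place the chosen route sets C5 first by asymmetric catalysis, uses it to relay the other centres, and has C1' present from the start as a carbon of diol 1.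

Key step: step 3

Assumption: the iridium–phosphoramidite catalyst is taken to show its usual facial preference with linear (E)-allyl carbonates; the ligand antipode is chosen so that ether 4 has the R configuration.

## Route

Step 1
Reactants: 1 (E)-but-2-ene-1,4-diol
Product: 2 (E)-but-2-ene-1,4-diyl dimethyl biscarbonate
Conditions: ClCO2Me (2.4 equiv), pyridine, CH2Cl2, 0 → 25 °C
Reagents that add atoms: methyl chloroformate, COC(=O)Cl
Why: O-acylation of both primary hydroxyl groups (carbonate formation); the symmetrical bis-carbonate avoids a statistical mono-protection, and after the first allylic substitution the second carbonate is no longer allylic and serves as the protecting group of the C1' oxygen.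

Step 2
Reactants: 2 (E)-but-2-ene-1,4-diyl dimethyl biscarbonate; 3 3-methylpenta-1,4-dien-3-ol
Product: 4 methyl (2R)-2-[(3-methylpenta-1,4-dien-3-yl)oxy]but-3-en-1-yl carbonate
Conditions: 3, n-BuLi, THF, 0 °C, then CuI; added to 2, [Ir(cod)Cl]2 (2 mol %), phosphoramidite L (4 mol %), THF, 25 °C (L = O,O'-(1,1'-binaphthalene-2,2'-diyl) N,N-bis(1-phenylethyl)phosphoramidite)
Reagents that add atoms: none
Why: Iridium-catalysed asymmetric allylic etherification: ionisation of one carbonate gives an allyl–iridium complex and the copper alkoxide of 3 attacks its substituted terminus, so the branched ether forms and C5 is set by the chiral ligand. Aliphatic alkoxides, hindered ones included, are suitable nucleophiles as their copper salts, and the CH2O-substituted allyl terminus is far less crowded than one bearing a fully substituted carbon.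

Step 3
Reactants: 4 methyl (2R)-2-[(3-methylpenta-1,4-dien-3-yl)oxy]but-3-en-1-yl carbonate
Product: 5 [(2R,5S)-5-ethenyl-5-methyl-2,5-dihydrofuran-2-yl]methyl methyl carbonate
Conditions: second-generation Grubbs catalyst RuCl2(H2IMes)(PCy3)(=CHPh) (3 mol %), CH2Cl2 (0.01 M), 40 °C
Reagents that add atoms: none
Why: The benzylidene exchanges onto the least hindered terminal alkene, the vinyl group on the secondary carbon C5; intramolecular [2+2] cycloaddition of this alkylidene with one of the two vinyl groups on the carbinol carbon gives a ruthenacyclobutane, and cycloreversion releases the ring and Ru=CH2, which carries the chain with loss of ethene. The closest known reaction type is the diastereoselective ring-closing metathesis of ethers of divinyl carbinols to 2-vinyl-2,5-dihydrofurans. The ring closes as a five-membered ring with the new C3=C4 bond endocyclic; closure between the two geminal vinyl groups would give a cyclopropene and is not possible, so the oxygen heterocycle is the only ring that can form. The new stereocentre C2 arises from the choice between the two diastereotopic vinyl groups and is controlled by the existing C5 centre, which itself is not touched. In the metallacyclobutane the CH2OCO2Me group at C5 and the spectator vinyl group at C2 should avoid the same face of the forming ring, which places the smaller methyl group cis to the C5 arm, as 19 requires. The step needs this group selection and chemoselectivity against oligomerisation through the surviving vinyl group. The first rests only on a 1,3-relation across the ring oxygen and is the weak point; the second is secured by high dilution and by the fully substituted carbon next to the surviving vinyl group.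

Step 4
Reactants: 5 [(2R,5S)-5-ethenyl-5-methyl-2,5-dihydrofuran-2-yl]methyl methyl carbonate
Product: 6 [(1S,2S,4S,5S)-4-ethenyl-4-methyl-3,6-dioxabicyclo[3.1.0]hexan-2-yl]methyl methyl carbonate
Conditions: mCPBA, Na2HPO4, CH2Cl2, 0 → 25 °C
Reagents that add atoms: 3-chloroperbenzoic acid, OOC(=O)c1cccc(Cl)c1
Why: Prilezhaev epoxidation; the cis-disubstituted ring alkene is more nucleophilic than the monosubstituted vinyl group, and the peracid should approach anti to the CH2OCO2Me group at C5, which puts the epoxide oxygen on the upper face (the face of C5–H) and fixes the configuration of the C3–O bond.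

Step 5
Reactants: 6 [(1S,2S,4S,5S)-4-ethenyl-4-methyl-3,6-dioxabicyclo[3.1.0]hexan-2-yl]methyl methyl carbonate
Product: 8 (2S,3S,5R)-2-ethenyl-5-(hydroxymethyl)-2-methyloxolan-3-ol, via epoxy alcohol 7 (not isolated)
Conditions: NaAlH2(OCH2CH2OMe)2 (excess), THF, 0 → 25 °C; aqueous sodium potassium tartrate
Reagents that add atoms: none
Why: The hydride first cleaves the carbonate; the resulting alkoxyaluminate on the lower face then delivers hydride within the molecule to the adjacent C4, anti to the epoxide oxygen (alkoxide-directed reductive opening of an epoxy alcohol), so the C3–O bond and its configuration stay intact. Attack from outside at C3 has to pass the cis methyl group on the fully substituted C2.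

Step 6
Reactants: 8 (2S,3S,5R)-2-ethenyl-5-(hydroxymethyl)-2-methyloxolan-3-ol
Product: 9 (2R,4S,5S)-5-ethenyl-4-hydroxy-5-methyloxolane-2-carboxylic acid
Conditions: TEMPO (cat.), PhI(OAc)2 (2.2 equiv), MeCN/H2O, 25 °C
Reagents that add atoms: water, O
Why: Nitroxyl-catalysed oxidation with a hypervalent iodine oxidant in wet solvent takes the primary alcohol through the aldehyde hydrate to the acid and leaves the hindered secondary alcohol alone; the C3 hydroxyl and the C5 carbon are trans, so no lactol or lactone can form.

Step 7
Reactants: 9 (2R,4S,5S)-5-ethenyl-4-hydroxy-5-methyloxolane-2-carboxylic acid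
Product: 10 methyl (2R,4S,5S)-5-ethenyl-4-hydroxy-5-methyloxolane-2-carboxylate
Conditions: MeI, KHCO3, DMF, 25 °C
Reagents that add atoms: iodomethane, CI
Why: SN2 alkylation of the carboxylate; bicarbonate does not deprotonate the secondary alcohol, which stays free for the next step.

Step 8
Reactants: 10 methyl (2R,4S,5S)-5-ethenyl-4-hydroxy-5-methyloxolane-2-carboxylate
Product: 12 methyl (2R,4R,5S)-4-bromo-5-ethenyl-5-methyloxolane-2-carboxylate, via triflate 11 (not isolated)
Conditions: Tf2O, 2,6-lutidine, CH2Cl2, −40 °C; then Bu4NBr, toluene, −40 → 25 °C
Reagents that add atoms: trifluoromethanesulfonic anhydride, O=S(=O)(OS(=O)(=O)C(F)(F)F)C(F)(F)F (atoms only in 11); tetrabutylammonium bromide, CCCC[N+](CCCC)(CCCC)CCCC.[Br-]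
Why: Sulfonate formation followed by SN2 displacement with bromide inverts C3 and puts bromine on the lower face, cis to the C2 methyl group and the C5 arm, as in the conversion of trans-4-hydroxyproline esters into cis-4-bromoproline esters. The carbinol is flanked by a fully substituted carbon, so a non-ionising solvent and a soluble bromide are used, and the ester at C5 is a poor neighbouring group.

Step 9
Reactants: 12 methyl (2R,4R,5S)-4-bromo-5-ethenyl-5-methyloxolane-2-carboxylate
Product: 14 methyl (2R,4R,5S)-4-bromo-5-formyl-5-methyloxolane-2-carboxylate, via ozonide 13 (not isolated)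
Conditions: O3, CH2Cl2, −78 °C; then PPh3, −78 → 25 °C
Reagents that add atoms: ozone, [O-][O+]=O
Why: Ozonolysis with reductive work-up; the vinyl group is the only alkene left, and the aldehyde has no α-hydrogen, so neither epimerisation at C2 nor β-elimination of the C3 bromide can follow.

Step 10
Reactants: 14 methyl (2R,4R,5S)-4-bromo-5-formyl-5-methyloxolane-2-carboxylate
Product: 15 methyl (2R,4R,5S)-4-bromo-5-[(E)-2-bromoethenyl]-5-methyloxolane-2-carboxylate
Conditions: CrBr2 (6 equiv), CHBr3 (2 equiv), THF, 0 → 25 °C
Reagents that add atoms: bromoform, BrC(Br)Br
Why: Takai olefination: the geminal dichromium species from bromoform adds to the aldehyde and anti elimination gives the (E)-bromoalkene; the bromide salt of divalent chromium avoids halide exchange to a chloroalkene, and the secondary alkyl bromide and the ester are inert to it at this temperature.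

Step 11
Reactants: 15 methyl (2R,4R,5S)-4-bromo-5-[(E)-2-bromoethenyl]-5-methyloxolane-2-carboxylate
Product: 16 1-[(2R,4R,5S)-4-bromo-5-[(E)-2-bromoethenyl]-5-methyloxolan-2-yl]-2-chloroethan-1-one
Conditions: ICH2Cl (2.5 equiv), MeLi·LiBr (2.4 equiv), THF/Et2O, −78 °C; AcOH at −78 °C
Reagents that add atoms: chloroiodomethane, ClCI
Why: Carbenoid homologation of an ester to an α-chloro ketone: chloromethyllithium, formed by iodine–lithium exchange in the presence of the ester, adds once, and the tetrahedral lithium alkoxide is stable at −78 °C and collapses to the ketone only on acidic quench. Iodine–lithium exchange on ICH2Cl is much faster than bromine–lithium exchange at the alkenyl or alkyl bromide.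

Step 12
Reactants: 16 1-[(2R,4R,5S)-4-bromo-5-[(E)-2-bromoethenyl]-5-methyloxolan-2-yl]-2-chloroethan-1-one
Product: 17 (2R)-2-[(2R,4R,5S)-4-bromo-5-[(E)-2-bromoethenyl]-5-methyloxolan-2-yl]-1-chloropropan-2-ol
Conditions: MeMgBr (1.5 equiv), CH2Cl2/Et2O, −78 °C; aqueous NH4Cl at −78 °C
Reagents that add atoms: methylmagnesium bromide, C[Mg]Br
Why: Chelation-controlled (Cram chelate) 1,2-addition to an α-alkoxy ketone: magnesium bridges the carbonyl oxygen and the ring oxygen O1, and the methyl group enters from the face of C5–H, anti to C4, which gives the R carbinol at C1'. The cold quench keeps the magnesium alkoxide from closing onto the CH2Cl group to an epoxide.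

Step 13
Reactants: 17 (2R)-2-[(2R,4R,5S)-4-bromo-5-[(E)-2-bromoethenyl]-5-methyloxolan-2-yl]-1-chloropropan-2-ol
Product: 19 (2S,3R,5R)-3-bromo-5-[(2R)-2-bromo-1-chloropropan-2-yl]-2-[(E)-2-bromoethenyl]-2-methyloxolane, via bromosulfite 18 (not isolated)
Conditions: SOBr2 (1.5 equiv), CH2Cl2, −40 → 0 °C, no amine base
Reagents that add atoms: thionyl bromide, O=S(Br)Br
Why: Deoxybromination of a tertiary alcohol through its bromosulfite: ionisation and collapse of the ion pair from the front side (SNi) should give the bromide with retention at C1'. If the cation is instead intercepted by the ring oxygen or the β-chlorine and reopened by bromide at the tertiary carbon, the two inversions lead to the same configuration. No amine is added, so that bimolecular elimination and free bromide do not compete with the ion-pair path.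

## Compound list

1 | (E)-but-2-ene-1,4-diol | OC/C=C/CO | starting material
2 | (E)-but-2-ene-1,4-diyl dimethyl biscarbonate | COC(=O)OC/C=C/COC(=O)OC | intermediate
3 | 3-methylpenta-1,4-dien-3-ol | C=CC(C)(O)C=C | starting material
4 | methyl (2R)-2-[(3-methylpenta-1,4-dien-3-yl)oxy]but-3-en-1-yl carbonate | C=C[C@@H](OC(C)(C=C)C=C)COC(=O)OC | intermediate
5 | [(2R,5S)-5-ethenyl-5-methyl-2,5-dihydrofuran-2-yl]methyl methyl carbonate | COC(=O)OC[C@H]1C=C[C@](C)(C=C)O1 | intermediate
6 | [(1S,2S,4S,5S)-4-ethenyl-4-methyl-3,6-dioxabicyclo[3.1.0]hexan-2-yl]methyl methyl carbonate | COC(=O)OC[C@H]1[C@@H]2O[C@@H]2[C@](C)(C=C)O1 | intermediate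
7 | [(1S,2S,4S,5S)-4-ethenyl-4-methyl-3,6-dioxabicyclo[3.1.0]hexan-2-yl]methanol (as its aluminate) | OC[C@H]1[C@@H]2O[C@@H]2[C@](C)(C=C)O1 | intermediate
8 | (2S,3S,5R)-2-ethenyl-5-(hydroxymethyl)-2-methyloxolan-3-ol | OC[C@H]1C[C@H](O)[C@](C)(C=C)O1 | intermediate
9 | (2R,4S,5S)-5-ethenyl-4-hydroxy-5-methyloxolane-2-carboxylic acid | OC(=O)[C@H]1C[C@H](O)[C@](C)(C=C)O1 | intermediate
10 | methyl (2R,4S,5S)-5-ethenyl-4-hydroxy-5-methyloxolane-2-carboxylate | COC(=O)[C@H]1C[C@H](O)[C@](C)(C=C)O1 | intermediate
11 | methyl (2R,4S,5S)-5-ethenyl-5-methyl-4-[(trifluoromethanesulfonyl)oxy]oxolane-2-carboxylate | COC(=O)[C@H]1C[C@H](OS(=O)(=O)C(F)(F)F)[C@](C)(C=C)O1 | intermediate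
12 | methyl (2R,4R,5S)-4-bromo-5-ethenyl-5-methyloxolane-2-carboxylate | COC(=O)[C@H]1C[C@@H](Br)[C@](C)(C=C)O1 | intermediate
13 | methyl (2R,4R,5S)-4-bromo-5-methyl-5-(1,2,4-trioxolan-3-yl)oxolane-2-carboxylate (mixture at the trioxolane carbon) | COC(=O)[C@H]1C[C@@H](Br)[C@](C)(C2OCOO2)O1 | intermediate
14 | methyl (2R,4R,5S)-4-bromo-5-formyl-5-methyloxolane-2-carboxylate | COC(=O)[C@H]1C[C@@H](Br)[C@](C)(C=O)O1 | intermediate
15 | methyl (2R,4R,5S)-4-bromo-5-[(E)-2-bromoethenyl]-5-methyloxolane-2-carboxylate | COC(=O)[C@H]1C[C@@H](Br)[C@](C)(/C=C/Br)O1 | intermediate
16 | 1-[(2R,4R,5S)-4-bromo-5-[(E)-2-bromoethenyl]-5-methyloxolan-2-yl]-2-chloroethan-1-one | ClCC(=O)[C@H]1C[C@@H](Br)[C@](C)(/C=C/Br)O1 | intermediate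
17 | (2R)-2-[(2R,4R,5S)-4-bromo-5-[(E)-2-bromoethenyl]-5-methyloxolan-2-yl]-1-chloropropan-2-ol | C[C@](O)(CCl)[C@H]1C[C@@H](Br)[C@](C)(/C=C/Br)O1 | intermediate
18 | (2R)-2-[(2R,4R,5S)-4-bromo-5-[(E)-2-bromoethenyl]-5-methyloxolan-2-yl]-1-chloropropan-2-yl bromosulfite | C[C@](OS(=O)Br)(CCl)[C@H]1C[C@@H](Br)[C@](C)(/C=C/Br)O1 | intermediate
19 | (2S,3R,5R)-3-bromo-5-[(2R)-2-bromo-1-chloropropan-2-yl]-2-[(E)-2-bromoethenyl]-2-methyloxolane | C[C@](Br)(CCl)[C@H]1C[C@@H](Br)[C@](C)(/C=C/Br)O1 | target

Total step count: 13. Longest linear sequence: 13 steps (1 to 19; alcohol 3 enters in step 2).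

## Steps least certain to work

**Step 3 (key step).** The likely failure is poor discrimination between the two diastereotopic vinyl groups. The only bias is the C5 centre acting across the ring oxygen, the two spectator groups at C2 (methyl and vinyl) are of similar size, and ring opening by the ruthenium methylidene under ethene can erode a kinetic preference. The fallback removes the group selection; it sets out from 2 and returns at 5. A tertiary alcohol with two different arms, racemic 1,1-dimethoxy-2-methylbut-3-en-2-ol F1 (from commercial 1,1-dimethoxypropan-2-one and vinylmagnesium bromide), is coupled as its copper alkoxide with 2 under the conditions of step 2. The two ethers, epimeric at the quaternary carbon, are separated and methyl (2R)-2-{[(2R)-1,1-dimethoxy-2-methylbut-3-en-2-yl]oxy}but-3-en-1-yl carbonate F2 is taken on. Ring-closing metathesis with the same ruthenium catalyst now finds one vinyl group on each carbon and should give [(2R,5R)-5-(dimethoxymethyl)-5-methyl-2,5-dihydrofuran-2-yl]methyl methyl carbonate F3 with no selection to make. Mild aqueous acid unmasks [(2R,5R)-5-formyl-5-methyl-2,5-dihydrofuran-2-yl]methyl methyl carbonate F4, and Wittig methylenation (Ph3P=CH2, THF, −78 → 0 °C) gives 5. The price is a separation of diastereomers in place of a selective ring closure.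

**Step 13.** The tertiary centre is deactivated by the β-chlorine and the β-oxygen. Ionisation may therefore be slow and may end in elimination to the alkenes, in loss of configuration through a free cation, in ring expansion when bromide opens an oxonium intermediate at C5, or in a hydride shift from C5. The fallback forms the C–Br bond by a radical addition instead of a substitution; it sets out from 16 and returns at 19. Methylenation of the ketone (Cp2Ti(CH2)ClAlMe2, THF, −40 → 0 °C) gives (2S,3R,5R)-3-bromo-2-[(E)-2-bromoethenyl]-5-(3-chloroprop-1-en-2-yl)-2-methyloxolane F5. Markovnikov hydrobromination by hydrogen-atom transfer (Co(acac)2, t-BuOOH, Et3SiH, TsBr, n-PrOH, 25 °C) puts hydrogen on the terminal CH2 and bromine on the tertiary radical. The constitution of 19 is then secure, but C1' is no longer controlled and 19 must be separated from its C1' epimer.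

**Step 8.** Rear-side attack of bromide at C3 has to pass the fully substituted C2. Slow substitution leaves room for E2 toward C4 (which regenerates the ring alkene), for a 1,2-methyl shift from C2 with ring-oxygen assistance, or for capture of the triflate by the ester carbonyl. The fallback uses an internal nucleophile and then a front-side substitution; it sets out from 9 and returns at 12. Intramolecular Mitsunobu reaction of 9 (PPh3, diisopropyl azodicarboxylate, THF) lets the C5 carboxylate, held on the lower face, displace the activated C3 oxygen with inversion to give (1R,4R,6S)-6-ethenyl-6-methyl-2,5-dioxabicyclo[2.2.1]heptan-3-one F6. Methanolysis (K2CO3, MeOH, 0 °C) gives methyl (2R,4R,5S)-5-ethenyl-4-hydroxy-5-methyloxolane-2-carboxylate F7, the C3 epimer of 10. Thionyl bromide (CH2Cl2, −40 °C) converts it into methyl (2R,4R,5S)-4-[(bromosulfinyl)oxy]-5-ethenyl-5-methyloxolane-2-carboxylate F8, which is collapsed from the front side with catalytic TiBr4 to give 12 with retention.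

**Step 5.** Hydride may enter at C3 instead of C4 if delivery from the alkoxyaluminate is not faster than attack from outside; the two positions are sterically close, one next to the cis methyl group on C2 and the other next to the cis CH2O group on C5. The fallback lets sterics alone decide the regiochemistry; it sets out from 5 and returns at 12 by way of F6. Methanolysis of the carbonate (K2CO3, MeOH) gives [(2R,5S)-5-ethenyl-5-methyl-2,5-dihydrofuran-2-yl]methanol F9. Hydroxyl-directed epoxidation (VO(acac)2, t-BuOOH, CH2Cl2) puts the epoxide on the lower face, syn to the CH2OH group, as [(1R,2S,4S,5R)-4-ethenyl-4-methyl-3,6-dioxabicyclo[3.1.0]hexan-2-yl]methanol F10. LiAlH4 must then attack from the upper face, where C4 is flanked only by C5–H while C3 is shielded by the vinyl group on the quaternary carbon, and this should give (2S,3R,5R)-2-ethenyl-5-(hydroxymethyl)-2-methyloxolan-3-ol F11. Its two hydroxyl groups are cis, so nitroxyl-catalysed oxidation (TEMPO, PhI(OAc)2, CH2Cl2) closes the lactol and oxidises it to lactone F6, which is carried to 12 through F7 and F8 as described for step 8.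

**Step 2.** The tertiary, doubly allylic alkoxide is a hindered nucleophile. The risks are low conversion, attack at the unsubstituted allyl terminus, or acyl transfer from a carbonate. The fallback changes the electrophile and the metal; it sets out from 3 and returns at 4. Palladium-catalysed addition of 3 to racemic 2-vinyloxirane (Pd2(dba)3, enantiopure N,N'-(cyclohexane-1,2-diyl)bis[2-(diphenylphosphanyl)benzamide], catalytic BEt3, CH2Cl2) uses the borane to tie the alcohol to the alkoxide of the opened epoxide and to deliver it to the internal allyl terminus. This dynamic kinetic asymmetric transformation should give (2R)-2-[(3-methylpenta-1,4-dien-3-yl)oxy]but-3-en-1-ol F12, and methyl chloroformate with pyridine converts it into 4.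

## Further compounds

F1 | step 3 | 1,1-dimethoxy-2-methylbut-3-en-2-ol (racemic) | COC(OC)C(C)(O)C=C
F2 | step 3 | methyl (2R)-2-{[(2R)-1,1-dimethoxy-2-methylbut-3-en-2-yl]oxy}but-3-en-1-yl carbonate | C=C[C@H](COC(=O)OC)O[C@](C)(C=C)C(OC)OC
F3 | step 3 | [(2R,5R)-5-(dimethoxymethyl)-5-methyl-2,5-dihydrofuran-2-yl]methyl methyl carbonate | COC(=O)OC[C@H]1C=C[C@](C)(C(OC)OC)O1
F4 | step 3 | [(2R,5R)-5-formyl-5-methyl-2,5-dihydrofuran-2-yl]methyl methyl carbonate | COC(=O)OC[C@H]1C=C[C@](C)(C=O)O1
F5 | step 13 | (2S,3R,5R)-3-bromo-2-[(E)-2-bromoethenyl]-5-(3-chloroprop-1-en-2-yl)-2-methyloxolane | C=C(CCl)[C@H]1C[C@@H](Br)[C@](C)(/C=C/Br)O1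
F6 | step 8 | (1R,4R,6S)-6-ethenyl-6-methyl-2,5-dioxabicyclo[2.2.1]heptan-3-one | C=C[C@]1(C)O[C@@H]2C[C@H]1OC2=O
F7 | step 8 | methyl (2R,4R,5S)-5-ethenyl-4-hydroxy-5-methyloxolane-2-carboxylate | COC(=O)[C@H]1C[C@@H](O)[C@](C)(C=C)O1
F8 | step 8 | methyl (2R,4R,5S)-4-[(bromosulfinyl)oxy]-5-ethenyl-5-methyloxolane-2-carboxylate | COC(=O)[C@H]1C[C@@H](OS(=O)Br)[C@](C)(C=C)O1
F9 | step 5 | [(2R,5S)-5-ethenyl-5-methyl-2,5-dihydrofuran-2-yl]methanol | OC[C@H]1C=C[C@](C)(C=C)O1
F10 | step 5 | [(1R,2S,4S,5R)-4-ethenyl-4-methyl-3,6-dioxabicyclo[3.1.0]hexan-2-yl]methanol | OC[C@H]1[C@H]2O[C@H]2[C@](C)(C=C)O1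
F11 | step 5 | (2S,3R,5R)-2-ethenyl-5-(hydroxymethyl)-2-methyloxolan-3-ol | OC[C@H]1C[C@@H](O)[C@](C)(C=C)O1
F12 | step 2 | (2R)-2-[(3-methylpenta-1,4-dien-3-yl)oxy]but-3-en-1-ol | C=C[C@@H](OC(C)(C=C)C=C)CO
A1 | alternative 1 | 1-{(2R,3R,5R)-5-[(2R)-2-bromo-1-chloropropan-2-yl]-2-methyl-2-[(trimethylsilyl)ethynyl]oxolan-3-yl}ethan-1-one | C[C@](Br)(CCl)[C@H]1C[C@@H](C(C)=O)[C@](C)(C#C[Si](C)(C)C)O1
A2 | alternative 2 | (2S,5R)-2-methyl-5-(prop-1-en-2-yl)-2-[(trimethylsilyl)ethynyl]oxolan-3-one | CC(=C)[C@H]1CC(=O)[C@](C)(C#C[Si](C)(C)C)O1
A3 | alternative 3 | (4S,5S)-4-(benzyloxy)-5-ethenyl-5-methyloxolan-2-one | O=C1C[C@H](OCc2ccccc2)[C@](C)(C=C)O1
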